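Starting material leaves the east flask so slowly that 72.3% of the charge still stands after 90.0 min. What counts is whether that slowness keeps it in first place at the asked time.

the same everywhere: starting material 2.2 M
- east: the very flask that is asked about, followed so far
- flask: time 5.0 h

east run (percent of the starting material charged)

| time / min | starting material / % | intermediate D / % | intermediate C / % | product / % | intermediate A / % | intermediate B / % |
|---|---|---|---|---|---|---|
| 6.00 | 97.8 | 0.2 | 0 | 0 | 1.9 | 0 |
| 20.0 | 94.2 | 0 | 0 | 0 | 6.3 | 0.3 |
| 30.0 | 90.1 | 0 | 0 | 0 | 9.5 | 1.4 |
| 50.0 | 83.4 | 0 | 0 | 0.4 | 15.3 | 1.7 |
| 60.0 | 81.1 | 0 | 1.0 | 0 | 16.8 | 1.9 |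
| 90.0 | 72.3 | 0.3 | 0.1 | 0 | 21.3 | 4.6 |

(scatter of a reading: 0.5 percentage points)

1. where most of what was charged as starting material, at 5.0 h is found (intermediate B / product / intermediate A / intermediate D / starting material / intermediate C)
2. the largest share itself, whichever of these holds it, in percent of the starting material charged



In the first instants the east flask holds starting material and, growing beside it, intermediate A. Read as a first-order decay, the last point gives 0.00360 min⁻¹. The symmetric case serves as the zero of the scale: for two consecutive first-order steps with the same constant k, the fraction in the intermediate divided by the fraction in the starting material equals kt. The two fractions are then equal at the crossing time, the inverse of k and so the mean lifetime of the starting material, 4.62 h. The asked time is later than that, at 1.08 on this scale.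

At the last reading of the east run, 90.0 min, the ratio reads 0.295 against 0.325 on the scale, so intermediate A runs a little under it. Intermediate B reads 4.6%, while intermediate D, the highest of the later species, reads 0.3%, under the scatter.

For the end, the decay leaves 33.9% of starting material. The same shortfall puts the ratio at 0.983, a near tie. Any return from intermediate B to intermediate A, which these readings cannot yet show, raises it. Without such a return, this reckoning leaves starting material narrowly ahead at 33.9%, with intermediate A at 33.3%.

The forecast named starting material at 35%, in “a close three-way split”.

The flask gives intermediate A at 41.4%, with starting material at 34.0%.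

    intermediate C ⇌ intermediate D (K = 0.430, k = 0.0340 min⁻¹)
    intermediate A ⇌ intermediate B (K = 0.420, k = 0.00700 min⁻¹)
    starting material → intermediate A (k = 0.00360 min⁻¹)
    intermediate C → product (k = 5.40 × 10⁻⁴ min⁻¹)
    intermediate B → intermediate C (k = 0.00630 min⁻¹)

Intermediates A and B relax towards each other with a half-life of 0.488 h by that step alone, both ways together, short against the asked time. At 5.0 h the ratio stands at 1.22, above the 1.08 of the scale. The same flask read at 80 min, earlier than the crossing time, stands at 0.289 on the scale and has starting material ahead, with a ratio of 0.275 and 75.0% still unreacted.

The numbers in the tables are simulated with constants of no real substance; the scatter is artificial.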